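**Retrosynthetic overview**
1. Last step: hydrogenolysis of a chlorine at C5 of ring A; the chlorine is lent only to steer the key step.
2. Key disconnection: O1–C8a and C4–C4a, both at once. Enabling feature: ring A carries the ring oxygen O1 and the ketone carbon C4 on the neighbouring carbons C8a and C4a, with only H at C5. This is the imprint of an aryne (C4a≡C8a) that has taken up an alkoxide and an acyl group.
3. Precursors: 3-chloro-5-methoxybenzyne (from an ortho-silylaryl triflate) and the O-trimethylsilyl ether of an (S)-β-hydroxy morpholine amide that already holds C2 with its aryl group, C3 and C4. The amide keeps C4 as a hemiaminal until acid work-up, so C2 is carried through with retention.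
4. The (S)-carbinol comes from asymmetric transfer hydrogenation of a β-keto amide, made by Claisen condensation of N-acetylmorpholine with a benzofuran-5-carboxylate.
5. Ring order: the furan ring of the benzofuran first (Sonogashira coupling/cycloisomerisation of an ortho-iodophenol), then ring C, closed onto the incoming ring A in the key step.

Key step: step 7

Assumption: the target is read as the (2S) enantiomer (CIP order at C2: O1 > benzofuranyl > C3 > H); the carbinol carbon of the β-hydroxy amide has the same order, so (S) maps onto (2S) when its C–O bond is kept.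

**Step 1**
Reactants: 1 methyl 4-hydroxy-3-iodobenzoate; 2 1-ethynyl-4-methoxybenzene
Product: 4 methyl 2-(4-methoxyphenyl)-1-benzofuran-5-carboxylate, via alkynylphenol 3 (not isolated)
Conditions: PdCl2(PPh3)2 (3 mol %), CuI (5 mol %), Et3N, DMF, 25 °C then 80 °C
Reagents that add atoms: none
Why: Sonogashira coupling at the C–I bond is followed in the same flask by 5-endo-dig cycloisomerisation of the ortho-alkynylphenol 3 (the phenol, made more acidic by the para ester, adds across the metal-activated alkyne), the standard tandem route to 2-arylbenzofurans.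

**Step 2**
Reactants: 4 methyl 2-(4-methoxyphenyl)-1-benzofuran-5-carboxylate; 5 1-(morpholin-4-yl)ethan-1-one (N-acetylmorpholine)
Product: 7 1-[2-(4-methoxyphenyl)-1-benzofuran-5-yl]-3-(morpholin-4-yl)propane-1,3-dione, via lithium enolate 6 (not isolated)
Conditions: 5 (2.2 equiv), LiN(i-Pr)2 (LDA, 2.1 equiv), THF, −78 °C; then 4, −78 → 0 °C; aq. NH4Cl
Reagents that add atoms: none
Why: Crossed Claisen condensation, in which the lithium amide enolate 6 acylates at the ester carbonyl of 4 and the second equivalent of 6 deprotonates the 1,3-dicarbonyl product, which drives the reaction and shields the new ketone from further addition.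

**Step 3**
Reactants: 7 1-[2-(4-methoxyphenyl)-1-benzofuran-5-yl]-3-(morpholin-4-yl)propane-1,3-dione
Product: 8 (3S)-3-hydroxy-3-[2-(4-methoxyphenyl)-1-benzofuran-5-yl]-1-(morpholin-4-yl)propan-1-one
Conditions: RuCl(p-cymene)[(S,S)-TsDPEN] (1 mol %), HCO2H–Et3N (5:2), CH2Cl2, 30 °C
Reagents that add atoms: none
Why: Noyori–Ikariya asymmetric transfer hydrogenation of an aryl ketone (β-keto amides are an established substrate class), in which the outer-sphere hydride transfer is steered by the CH–π contact between the aryl group and the p-cymene ligand, so the (S,S)-ligand should give the (S)-carbinol as it does with aryl methyl ketones, and the (R,R)-catalyst would be used should the sense prove to be the reverse.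

**Step 4**
Reactants: 8 (3S)-3-hydroxy-3-[2-(4-methoxyphenyl)-1-benzofuran-5-yl]-1-(morpholin-4-yl)propan-1-one
Product: 9 (3S)-3-[2-(4-methoxyphenyl)-1-benzofuran-5-yl]-1-(morpholin-4-yl)-3-[(trimethylsilyl)oxy]propan-1-one
Conditions: TMSCl (1.2 equiv), imidazole (2 equiv), CH2Cl2, 0 °C; neutral work-up
Reagents that add atoms: chlorotrimethylsilane C[Si](C)(C)Cl
Why: Standard O-silylation of a secondary alcohol, which removes the O–H proton so that fluoride can later release a proton-free alkoxide, and which does not touch the stereocentre.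

**Step 5**
Reactants: 10 2-chloro-4-methoxyphenol
Product: 11 2-bromo-6-chloro-4-methoxyphenol
Conditions: NBS (1.0 equiv), i-Pr2NH (10 mol %), CH2Cl2, 0 °C
Reagents that add atoms: N-bromosuccinimide O=C1CCC(=O)N1Br
Why: Electrophilic aromatic bromination under amine-mediated NBS conditions that favour the position ortho to the phenol OH; the para position is blocked by OMe and C6 is the only free ortho position.

**Step 6**
Reactants: 11 2-bromo-6-chloro-4-methoxyphenol
Product: 15 2-chloro-4-methoxy-6-(trimethylsilyl)phenyl trifluoromethanesulfonate, via aryl silyl ether 12 (not isolated), via aryllithium 13 (not isolated), via lithium phenolate 14 (not isolated)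
Conditions: HMDS, THF, 65 °C, evaporate; n-BuLi (1.1 equiv), THF, −78 °C; then Tf2O (1.2 equiv), −78 → 0 °C
Reagents that add atoms: hexamethyldisilazane C[Si](C)(C)N[Si](C)(C)C; trifluoromethanesulfonic anhydride O=S(=O)(OS(=O)(=O)C(F)(F)F)C(F)(F)F
Why: One-flask route to ortho-silylaryl triflates by O-silylation, bromine–lithium exchange (C–Br reacts, C–Cl does not at −78 °C), anionic 1,3 O→C silyl shift (retro-Brook rearrangement) of 13 to the phenolate 14 and O-triflation; chlorine is meta to the lithiated carbon, so no aryne can form at this stage.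

**Step 7**
Reactants: 9 (3S)-3-[2-(4-methoxyphenyl)-1-benzofuran-5-yl]-1-(morpholin-4-yl)-3-[(trimethylsilyl)oxy]propan-1-one; 15 2-chloro-4-methoxy-6-(trimethylsilyl)phenyl trifluoromethanesulfonate (1.3 equiv)
Product: 20 (2S)-5-chloro-7-methoxy-2-[2-(4-methoxyphenyl)-1-benzofuran-5-yl]-2,3-dihydro-4H-chromen-4-one, via potassium alkoxide 16 (not isolated), via chloromethoxybenzyne 17 (not isolated), via aryl anion 18 (not isolated), via hemiaminal alkoxide 19 (not isolated)
Conditions: KF (4 equiv), 18-crown-6 (4 equiv), THF, −20 → 25 °C; then 1 M HCl, 0 °C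
Reagents that add atoms: none
Why: Proposed new method: fluoride removes both trimethylsilyl groups, so the alkoxide 16 and the aryne 17 meet in a medium without protons; the alkoxide oxygen adds to the aryne carbon remote from chlorine (O1–C8a bond) and leaves the aryl anion 18 on the carbon next to chlorine, and this anion attacks the morpholine amide carbonyl in a 6-exo-trig closure of ring C (C4–C4a bond) to give the tetrahedral alkoxide 19, which the acid quench turns into the ketone with loss of morpholine. The closest known reaction type is the fluoride-induced annulation of arynes with salicylate esters to xanthones (heteroatom addition, then acyl transfer to the aryl anion), together with the O-arylation of aliphatic alkoxides by arynes and the Parham cyclisation of aryl anions onto tertiary amides; an aliphatic β-silyloxy amide has not been used as the four-atom partner. No stereocentre of the product is made here: C2 keeps its (S) configuration because its C–O bond is never broken, the amide α-hydrogens are too weakly acidic for retro-aldol cleavage or elimination, and C4 stays a non-enolisable hemiaminal (its own configuration is lost on quench) as long as base is present. The step needs regioselective alkoxide addition and an acyl transfer faster than loss of chloride from the 2-chloroaryl anion. The first is secured by the inductive and distortion effect of the chlorine beside the triple bond, helped by the bulk of the secondary alkoxide and opposed only weakly by the remote methoxy group; the second by the choice of chlorine over bromine or a sulfonate and by the six-membered transition state.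

**Step 8**
Reactants: 20 (2S)-5-chloro-7-methoxy-2-[2-(4-methoxyphenyl)-1-benzofuran-5-yl]-2,3-dihydro-4H-chromen-4-one
Product: 21 (2S)-7-methoxy-2-[2-(4-methoxyphenyl)-1-benzofuran-5-yl]-2,3-dihydro-4H-chromen-4-one
Conditions: H2 (1 atm), 10% Pd/C, NaOAc (1.5 equiv), EtOAc, 25 °C
Reagents that add atoms: none
Why: Catalytic hydrogenolysis (hydrodechlorination) of an aryl chloride activated by the ortho carbonyl, with acetate buffering the HCl so that neither acid-promoted cleavage of the benzylic C2–O1 bond nor base-promoted ring opening to a chalcone should occur, and C2 keeps its configuration.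

**Compound list**
1 | methyl 4-hydroxy-3-iodobenzoate | COC(=O)c1ccc(O)c(I)c1 | starting material
2 | 1-ethynyl-4-methoxybenzene | C#Cc1ccc(OC)cc1 | starting material
3 | methyl 4-hydroxy-3-[(4-methoxyphenyl)ethynyl]benzoate | COC(=O)c1ccc(O)c(C#Cc2ccc(OC)cc2)c1 | intermediate
4 | methyl 2-(4-methoxyphenyl)-1-benzofuran-5-carboxylate | COC(=O)c1ccc2oc(-c3ccc(OC)cc3)cc2c1 | intermediate
5 | 1-(morpholin-4-yl)ethan-1-one (N-acetylmorpholine) | CC(=O)N1CCOCC1 | starting material
6 | lithium 1-(morpholin-4-yl)ethen-1-olate | [Li+].[O-]C(=C)N1CCOCC1 | intermediate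
7 | 1-[2-(4-methoxyphenyl)-1-benzofuran-5-yl]-3-(morpholin-4-yl)propane-1,3-dione | O=C(CC(=O)N1CCOCC1)c1ccc2oc(-c3ccc(OC)cc3)cc2c1 | intermediate
8 | (3S)-3-hydroxy-3-[2-(4-methoxyphenyl)-1-benzofuran-5-yl]-1-(morpholin-4-yl)propan-1-one | O=C(C[C@H](O)c1ccc2oc(-c3ccc(OC)cc3)cc2c1)N1CCOCC1 | intermediate
9 | (3S)-3-[2-(4-methoxyphenyl)-1-benzofuran-5-yl]-1-(morpholin-4-yl)-3-[(trimethylsilyl)oxy]propan-1-one | C[Si](C)(C)O[C@@H](CC(=O)N1CCOCC1)c1ccc2oc(-c3ccc(OC)cc3)cc2c1 | intermediate
10 | 2-chloro-4-methoxyphenol | COc1ccc(O)c(Cl)c1 | starting material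
11 | 2-bromo-6-chloro-4-methoxyphenol | COc1cc(Cl)c(O)c(Br)c1 | intermediate
12 | (2-bromo-6-chloro-4-methoxyphenoxy)trimethylsilane | COc1cc(Cl)c(O[Si](C)(C)C)c(Br)c1 | intermediate
13 | {3-chloro-5-methoxy-2-[(trimethylsilyl)oxy]phenyl}lithium | COc1cc(Cl)c(O[Si](C)(C)C)c([Li])c1 | intermediate
14 | lithium 2-chloro-4-methoxy-6-(trimethylsilyl)phenolate | [Li+].COc1cc(Cl)c([O-])c([Si](C)(C)C)c1 | intermediate
15 | 2-chloro-4-methoxy-6-(trimethylsilyl)phenyl trifluoromethanesulfonate | COc1cc(Cl)c(OS(=O)(=O)C(F)(F)F)c([Si](C)(C)C)c1 | intermediate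
16 | potassium (1S)-1-[2-(4-methoxyphenyl)-1-benzofuran-5-yl]-3-(morpholin-4-yl)-3-oxopropan-1-olate | [K+].[O-][C@@H](CC(=O)N1CCOCC1)c1ccc2oc(-c3ccc(OC)cc3)cc2c1 | intermediate
17 | 1-chloro-2,3-didehydro-5-methoxybenzene (3-chloro-5-methoxybenzyne) | COC1=CC#CC(Cl)=C1 | intermediate
18 | potassium 2-chloro-4-methoxy-6-{(1S)-1-[2-(4-methoxyphenyl)-1-benzofuran-5-yl]-3-(morpholin-4-yl)-3-oxopropoxy}benzen-1-ide | [K+].COc1cc(Cl)[c-]c(O[C@@H](CC(=O)N2CCOCC2)c2ccc3oc(-c4ccc(OC)cc4)cc3c2)c1 | intermediate
19 | potassium (2S)-5-chloro-7-methoxy-2-[2-(4-methoxyphenyl)-1-benzofuran-5-yl]-4-(morpholin-4-yl)-3,4-dihydro-2H-chromen-4-olate (either configuration at C4) | [K+].COc1cc(Cl)c2c(c1)O[C@H](c1ccc3oc(-c4ccc(OC)cc4)cc3c1)CC2([O-])N1CCOCC1 | intermediate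
20 | (2S)-5-chloro-7-methoxy-2-[2-(4-methoxyphenyl)-1-benzofuran-5-yl]-2,3-dihydro-4H-chromen-4-one | COc1cc(Cl)c2c(c1)O[C@H](c1ccc3oc(-c4ccc(OC)cc4)cc3c1)CC2=O | intermediate
21 | (2S)-7-methoxy-2-[2-(4-methoxyphenyl)-1-benzofuran-5-yl]-2,3-dihydro-4H-chromen-4-one | COc1ccc(-c2cc3cc([C@@H]4CC(=O)c5ccc(OC)cc5O4)ccc3o2)cc1 | target

Total step count: 8. Longest linear sequence: 6 steps (steps 1, 2, 3, 4, 7, 8); steps 5 and 6 make the aryne precursor on a side branch.

**Steps most likely to fail**

Step 7 (proposed new method). The aryl anion may pick up a proton or expel chloride (giving a second aryne) before it reaches the amide carbonyl, or the alkoxide may add with poor regioselectivity or be lost to retro-aldol cleavage. The fallback is known chemistry, a palladium-catalysed asymmetric conjugate addition of an arylboronic acid to a chromone; it sets out from 2 and comes back at 21.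
- 2 and commercial 4-bromo-2-iodophenol (Oc1ccc(Br)cc1I) under the conditions of step 1 give, through 4-bromo-2-[(4-methoxyphenyl)ethynyl]phenol F1 (not isolated; the C–I bond couples in preference to C–Br), 5-bromo-2-(4-methoxyphenyl)-1-benzofuran F2.
- Borylation (B2(OH)4, Pd(OAc)2, XPhos, KOAc, EtOH, 80 °C) gives [2-(4-methoxyphenyl)-1-benzofuran-5-yl]boronic acid F3.
- F3 and commercial 7-methoxy-4H-chromen-4-one (COc1ccc2c(c1)occc2=O) with Pd(OCOCF3)2, (R)-t-BuPyOx, NH4PF6 and H2O in ClCH2CH2Cl at 60 °C should give 21 directly. The ligand enantiomer is the one expected, by analogy with additions to cyclic enones, to deliver the aryl group to the face that gives (2S).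
- Ring A then comes ready-made and no chlorine is needed.

Step 8. The hydrogenolysis may run on to the benzylic C2–O1 bond, the C4 carbonyl or the furan double bond, or the C–Cl cleavage may stall. The fallback lends bromine instead of chlorine to C5 and removes it by a radical chain under neutral conditions; it sets out from 9 and comes back at 21.
- Commercial 2,6-dibromo-4-methoxyphenol (COc1cc(Br)c(O)c(Br)c1) is taken through the sequence of step 6: (2,6-dibromo-4-methoxyphenoxy)trimethylsilane F4, the aryllithium {3-bromo-5-methoxy-2-[(trimethylsilyl)oxy]phenyl}lithium F5 and lithium 2-bromo-4-methoxy-6-(trimethylsilyl)phenolate F6 (none isolated) lead to 2-bromo-4-methoxy-6-(trimethylsilyl)phenyl trifluoromethanesulfonate F7.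
- 9 and F7 under the conditions of step 7, held at −20 °C because a 2-bromoaryl anion loses halide faster, should give, through 1-bromo-2,3-didehydro-5-methoxybenzene F8, the potassium aryl anion F9 and the potassium hemiaminal alkoxide F10 (none isolated), (2S)-5-bromo-7-methoxy-2-[2-(4-methoxyphenyl)-1-benzofuran-5-yl]-2,3-dihydro-4H-chromen-4-one F11.
- Bu3SnH and AIBN in toluene at 80 °C then replace bromine by hydrogen to give 21.

Step 6. The O→C silyl shift may be incomplete, butyllithium may attack silicon or the C–Cl bond, and the phenolate flanked by Cl and SiMe3 may be triflated slowly. The fallback uses directed ortho-metalation in place of halogen–lithium exchange; it sets out from 10 and comes back at 15, so step 5 is no longer needed.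
- 10 and isopropyl isocyanate (CC(C)N=C=O) with Et3N give 2-chloro-4-methoxyphenyl N-isopropylcarbamate F12.
- TBSOTf and TMEDA in Et2O mask the N–H as the N-silyl carbamate F13 (not isolated); n-BuLi at −78 °C lithiates C6, ortho to the carbamate, to give the aryllithium F14 (not isolated); TMSCl gives the C-silylated N-silyl carbamate F15 (not isolated), which loses the N-silyl group on aqueous work-up to give 2-chloro-4-methoxy-6-(trimethylsilyl)phenyl N-isopropylcarbamate F16.
- DBU and Et2NH in MeCN at 40 °C cleave the carbamate to 2-chloro-4-methoxy-6-(trimethylsilyl)phenol F17 (not isolated), and PhNTf2 in the same flask gives 15.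

**Further compounds**
F1 | step 7 | 4-bromo-2-[(4-methoxyphenyl)ethynyl]phenol | Oc1ccc(Br)cc1C#Cc1ccc(OC)cc1
F2 | step 7 | 5-bromo-2-(4-methoxyphenyl)-1-benzofuran | Brc1ccc2oc(-c3ccc(OC)cc3)cc2c1
F3 | step 7 | [2-(4-methoxyphenyl)-1-benzofuran-5-yl]boronic acid | OB(O)c1ccc2oc(-c3ccc(OC)cc3)cc2c1
F4 | step 8 | (2,6-dibromo-4-methoxyphenoxy)trimethylsilane | COc1cc(Br)c(O[Si](C)(C)C)c(Br)c1
F5 | step 8 | {3-bromo-5-methoxy-2-[(trimethylsilyl)oxy]phenyl}lithium | COc1cc(Br)c(O[Si](C)(C)C)c([Li])c1
F6 | step 8 | lithium 2-bromo-4-methoxy-6-(trimethylsilyl)phenolate | [Li+].COc1cc(Br)c([O-])c([Si](C)(C)C)c1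
F7 | step 8 | 2-bromo-4-methoxy-6-(trimethylsilyl)phenyl trifluoromethanesulfonate | COc1cc(Br)c(OS(=O)(=O)C(F)(F)F)c([Si](C)(C)C)c1
F8 | step 8 | 1-bromo-2,3-didehydro-5-methoxybenzene | COC1=CC#CC(Br)=C1
F9 | step 8 | potassium 2-bromo-4-methoxy-6-{(1S)-1-[2-(4-methoxyphenyl)-1-benzofuran-5-yl]-3-(morpholin-4-yl)-3-oxopropoxy}benzen-1-ide | [K+].COc1cc(Br)[c-]c(O[C@@H](CC(=O)N2CCOCC2)c2ccc3oc(-c4ccc(OC)cc4)cc3c2)c1
F10 | step 8 | potassium (2S)-5-bromo-7-methoxy-2-[2-(4-methoxyphenyl)-1-benzofuran-5-yl]-4-(morpholin-4-yl)-3,4-dihydro-2H-chromen-4-olate | [K+].COc1cc(Br)c2c(c1)O[C@H](c1ccc3oc(-c4ccc(OC)cc4)cc3c1)CC2([O-])N1CCOCC1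
F11 | step 8 | (2S)-5-bromo-7-methoxy-2-[2-(4-methoxyphenyl)-1-benzofuran-5-yl]-2,3-dihydro-4H-chromen-4-one | COc1cc(Br)c2c(c1)O[C@H](c1ccc3oc(-c4ccc(OC)cc4)cc3c1)CC2=O
F12 | step 6 | 2-chloro-4-methoxyphenyl N-isopropylcarbamate | COc1ccc(OC(=O)NC(C)C)c(Cl)c1
F13 | step 6 | 2-chloro-4-methoxyphenyl N-(tert-butyldimethylsilyl)-N-isopropylcarbamate | COc1ccc(OC(=O)N(C(C)C)[Si](C)(C)C(C)(C)C)c(Cl)c1
F14 | step 6 | [2-{[(tert-butyldimethylsilyl)(isopropyl)carbamoyl]oxy}-3-chloro-5-methoxyphenyl]lithium | COc1cc(Cl)c(OC(=O)N(C(C)C)[Si](C)(C)C(C)(C)C)c([Li])c1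
F15 | step 6 | 2-chloro-4-methoxy-6-(trimethylsilyl)phenyl N-(tert-butyldimethylsilyl)-N-isopropylcarbamate | COc1cc(Cl)c(OC(=O)N(C(C)C)[Si](C)(C)C(C)(C)C)c([Si](C)(C)C)c1
F16 | step 6 | 2-chloro-4-methoxy-6-(trimethylsilyl)phenyl N-isopropylcarbamate | COc1cc(Cl)c(OC(=O)NC(C)C)c([Si](C)(C)C)c1
F17 | step 6 | 2-chloro-4-methoxy-6-(trimethylsilyl)phenol | COc1cc(Cl)c(O)c([Si](C)(C)C)c1
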